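**Plan**

1. Numbering (used for every compound): ring carbons C1 (CH–OAng), C2 (CH2), C3 (CH–OAng), C4 (C–CH3), C5, C6, C7 (three CH), C8 (C=O), C9 (CH2), C10 (CH–CH3), C11 (C bearing CH3 and CH2OH). Enabling feature: C4 and C6 are the 1,3-corners of the cyclobutane C4–C5–C6–C7 and are tied together by the bridge C3–C2–C1–C11. This bicyclo[4.1.1]octane is what opening the central bond of a bicyclo[1.1.0]butane with a four-atom partner delivers.
2. Cuts, in retrosynthetic order: the two angelate C–O bonds; C10–CH3 and C9–C10 of the six-membered ring C5–C10–C9–C8–C7 (cuprate, aldol); the C1/C3 oxygen functions and the C11–CH2OH bond; C6–C11 and C3–C4 (annulation); C4–C6 and C4–C7 of the bicyclobutane (carbene addition).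
3. Forward order: acyclic diazo ester → bicyclobutane with both side chains exo → seven-membered ring across the cyclobutane (step 7) → C11 quaternisation and C1/C3 oxygenation → C4 ester to methyl → six-membered ring on the opposite cyclobutane face → angelates.
4. Stereochemistry: C5 from (S)-benzyl glycidyl ether by Claisen chirality transfer, C7 from the E-alkene; C4/C6 from opening of the bicyclobutane on its endo face; C11 from a ligand-controlled hydroxymethylation; C1 and C3 from two internal hydride deliveries relayed from the C11–CH2OH group; C10 from cuprate addition anti to the C4 methyl.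
5. Descriptors in names: the "upper" cyclobutane face carries the C4 ester (later CH3), H-6 and the C5/C7 side chains; the "lower" face carries the C3–C2–C1–C11 bridge; a bridge substituent points to the C5 side or to the C7 side.

Key step: step 7

Assumption: the two faces of the C11 enol silane differ only through the remote C5/C7 side chains, so the hydroxymethylation of step 10 is treated as ligand-controlled; the (R,R)-ligand is written by analogy with 2-methylcycloalkanone enol silanes, and its mirror image would be taken if the sense proved opposite.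

**Route**

Step 1
Reactants: 1 (S)-benzyl glycidyl ether
Product: 2 (S)-1-(benzyloxy)but-3-en-2-ol
Conditions: Me3S+ I− (3.5 equiv), n-BuLi (3.3 equiv), THF, −10 °C → rt
Reagents that add atoms: trimethylsulfonium iodide, C[S+](C)C.[I-]
Why: Dimethylsulfonium methylide opens the epoxide at its CH2 terminus and the resulting β-alkoxy sulfonium ylide eliminates dimethyl sulfide (ylide-mediated one-carbon homologation of an epoxide to an allylic alcohol), so the C–O stereocentre is carried over unchanged.

Step 2
Reactants: 2 (S)-1-(benzyloxy)but-3-en-2-ol; 3 allyloxy(tert-butyl)dimethylsilane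
Product: 4 (S,E)-1-(benzyloxy)-5-(tert-butyldimethylsilyloxy)pent-3-en-2-ol
Conditions: 3 (3 equiv), second-generation Hoveyda–Grubbs catalyst (3 mol %), CH2Cl2, 40 °C
Reagents that add atoms: none
Why: Olefin cross-metathesis of two terminal alkenes with loss of ethylene should give the E-disubstituted alkene, as is usual for secondary allylic alcohols paired with allyl silyl ethers.

Step 3
Reactants: 4 (S,E)-1-(benzyloxy)-5-(tert-butyldimethylsilyloxy)pent-3-en-2-ol; 5 trimethyl orthoacetate
Product: 7 methyl (R,E)-6-(benzyloxy)-3-[(tert-butyldimethylsilyloxy)methyl]hex-4-enoate, via ketene acetal 6 (not isolated)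
Conditions: MeC(OMe)3 (6 equiv), EtCO2H (5 mol %), xylene, 135 °C, MeOH distilled off
Reagents that add atoms: none
Why: Johnson–Claisen rearrangement through a chair transition state with the CH2OBn group equatorial transfers the carbinol configuration to the new C–C stereocentre (future C5) and leaves an E-alkene.

Step 4
Reactants: 7 methyl (R,E)-6-(benzyloxy)-3-[(tert-butyldimethylsilyloxy)methyl]hex-4-enoate
Product: 9 methyl (S,E)-6-(benzyloxy)-3-[(tert-butyldimethylsilyloxy)methyl]-2-diazohex-4-enoate, via trifluoroacetyl ester 8 (not isolated)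
Conditions: LiN(SiMe3)2, THF, −78 °C, then CF3CO2CH2CF3; then MsN3, Et3N, MeCN, rt
Reagents that add atoms: methanesulfonyl azide, CS(=O)(=O)N=[N+]=[N-]; 2,2,2-trifluoroethyl trifluoroacetate, O=C(OCC(F)(F)F)C(F)(F)F (its acyl group is in 8 only)
Why: Deacylative Regitz diazo transfer, in which Claisen trifluoroacetylation activates the ester α-carbon so that the sulfonyl azide delivers N2 with loss of the trifluoroacetyl group, leaves the neighbouring stereocentre untouched.

Step 5
Reactants: 9 methyl (S,E)-6-(benzyloxy)-3-[(tert-butyldimethylsilyloxy)methyl]-2-diazohex-4-enoate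
Product: 10 methyl 2-exo-(benzyloxymethyl)-4-exo-[(tert-butyldimethylsilyloxy)methyl]bicyclo[1.1.0]butane-1-carboxylate
Conditions: Rh2(O2CCPh3)4 (1 mol %), toluene, −78 → −40 °C, slow addition of 9
Reagents that add atoms: none
Why: Rhodium-carbene intramolecular cyclopropanation of the allylic alkene (the established passage from 2-diazopent-4-enoates to bicyclobutane-1-carboxylates) should set C4, C6 and C7, because the bulky carboxylate and low temperature disfavour 1,2-hydride shift, the E-alkene places CH2OBn exo on C7 stereospecifically, and the C5 centre steers the carbene to the alkene face that keeps CH2OTBS on the convex side.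

Step 6
Reactants: 11 ethyl vinyl ketone
Product: 12 (Z)-3-(triethylsilyloxy)penta-1,3-diene
Conditions: Et3SiOTf, Et3N, Et2O, 0 °C
Reagents that add atoms: triethylsilyl trifluoromethanesulfonate, CC[Si](CC)(CC)OS(=O)(=O)C(F)(F)F
Why: Soft enolisation with a silyl triflate and an amine at the only enolisable position should give the Z-configured 2-silyloxydiene.

Step 7
Reactants: 10 methyl 2-exo-(benzyloxymethyl)-4-exo-[(tert-butyldimethylsilyloxy)methyl]bicyclo[1.1.0]butane-1-carboxylate; 12 (Z)-3-(triethylsilyloxy)penta-1,3-diene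
Product: 14 methyl 7-(benzyloxymethyl)-8-[(tert-butyldimethylsilyloxy)methyl]-2-methyl-3-oxobicyclo[4.1.1]octane-6-carboxylate (C1 ketone; both C11 epimers), via triethylsilyl enol ether 13 (not isolated)
Conditions: 12 (2 equiv), HNTf2 (10 mol %, gives Et3SiNTf2 in situ), CH2Cl2, −78 → −30 °C; then 0.5 M HCl, THF, 0 °C
Reagents that add atoms: none
Why: Proposed new method: HNTf2 protodesilylates a little of 12 to Et3SiNTf2, which silylates the ester carbonyl of 10 and polarises the central C4–C6 bond; the enol-silane carbon C11 of 12 then attacks C6 along the back lobe of that bond (SN2-like, with release of roughly 40 kcal/mol of strain) to give a C4 silyl ketene acetal and an O-silylated vinyl ketone, and the ketene acetal adds to the enone terminus C3 (intramolecular Mukaiyama–Michael), returning the silyl cation and leaving enol ether 13, which the acidic quench hydrolyses. The closest known reaction type is the Lewis-acid-catalysed formal [4+2] annulation of acyl bicyclobutanes with silyl dienol ethers to bicyclo[4.1.1]octanes, so far confined to bridgehead-aryl, wing-unsubstituted substrates, together with triflimide-catalysed Mukaiyama–Michael additions of enol silanes to acrylates. The seven-membered ring (C4–C3–C2–C1–C11–C6 plus C5 or C7) closes in the 7-endo-trig mode. C4 and C6 are set together: both back lobes lie on the endo face, so the new bridge is cis across the cyclobutane and trans to the exo side chains on C5 and C7, as in the target, whereas C11 forms without control, is drawn unassigned and becomes trigonal again in step 9. The step needs attack at C6 and not C4, and 1,4- and not 1,2-closure of the enolate: the ester fixes the polarity of the central bond, the exo-only substitution leaves the endo face open, and the strained, reversible aldol alternative (a bicyclo[2.1.1]hexane) should drain into the Michael product.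

Step 8
Reactants: 14 C1 ketone
Product: 16 C2–C3 enone (C11 unassigned), via trimethylsilyl enol ether 15 (not isolated)
Conditions: LiN(i-Pr)2, Me3SiCl, THF, −78 °C; then Pd(OAc)2 (1.1 equiv), MeCN, rt
Reagents that add atoms: chlorotrimethylsilane, C[Si](C)(C)Cl (its silyl group is in 15 only)
Why: Kinetic deprotonation at the less hindered C2 methylene followed by Saegusa–Ito oxidation of the enol silane should place the double bond at C2–C3.

Step 9
Reactants: 16 C2–C3 enone
Product: 17 2-(trimethylsilyloxy)diene C11=C1(OSiMe3)–C2=C3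
Conditions: Me3SiOTf, Et3N, CH2Cl2, 0 °C
Reagents that add atoms: trimethylsilyl trifluoromethanesulfonate, C[Si](C)(C)OS(=O)(=O)C(F)(F)F
Why: Soft enolisation can occur only at C11, since C4 carries no γ-hydrogen, and should give the cross-conjugated silyl dienol ether in which C11 is trigonal.

Step 10
Reactants: 17 2-(trimethylsilyloxy)diene
Product: 18 C11-hydroxymethyl enone (CH2OH to the C7 side, CH3 to the C5 side)
Conditions: Sc(OTf)3 (10 mol %), (R,R)-6,6'-bis(1-hydroxy-2,2-dimethylpropyl)-2,2'-bipyridine (12 mol %), 37% aq. HCHO (5 equiv), DME/H2O 9:1, −20 °C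
Reagents that add atoms: formaldehyde, C=O
Why: Catalytic enantioselective Mukaiyama aldol hydroxymethylation of an enol silane in aqueous medium, in which the chiral scandium–bipyridine complex should deliver formaldehyde to the C11 face on the C7 side, a choice the substrate cannot make by itself.

Step 11
Reactants: 18 C11-hydroxymethyl enone
Product: 19 C2,C3-epoxy ketone (both epoxide faces)
Conditions: t-BuOOH, DBU, CH2Cl2, 0 °C → rt
Reagents that add atoms: tert-butyl hydroperoxide, CC(C)(C)OO
Why: Weitz–Scheffer nucleophilic epoxidation of the enone, whose facial outcome is irrelevant because C3 becomes a carbonyl carbon in the next step.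

Step 12
Reactants: 19 C2,C3-epoxy ketone
Product: 20 C1,C3-diketone
Conditions: Pd(PPh3)4 (5 mol %), dppe (5 mol %), toluene, 80 °C
Reagents that add atoms: none
Why: Isomerisation of an α,β-epoxy ketone to the 1,3-diketone by a zerovalent palladium catalyst (C–O oxidative addition at C2, β-hydride elimination of H-3, tautomerisation) runs under neutral conditions that should spare the β-hydroxy ketone.

Step 13
Reactants: 20 C1,C3-diketone
Product: 22 triol (C1–OH to the C5 side, C3–OH to the C7 side), via hydroxy ketone 21 (not isolated)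
Conditions: Me4NBH(OAc)3 (8 equiv), MeCN/AcOH 1:1, −30 → 0 °C
Reagents that add atoms: none
Why: Evans–Saksena directed reduction used twice in one pot: the acetoxyborohydride bound to the C11–CH2OH oxygen delivers hydride to C1 on the C7 side so that the new hydroxyl points to the C5 side (trans to CH2OH), and the C1 alkoxyborohydride then reduces the C3 ketone internally to the anti 1,3-diol with C3–OH on the C7 side, while the ester, lacking a directing hydroxyl, is not reduced.

Step 14
Reactants: 22 triol
Product: 23 primary tert-butyldiphenylsilyl ether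
Conditions: t-BuPh2SiCl (1.1 equiv), imidazole, DMF, 0 °C
Reagents that add atoms: tert-butyl(chloro)diphenylsilane, CC(C)(C)[Si](Cl)(c1ccccc1)c1ccccc1
Why: Silylation should be selective for the primary alcohol over the two neopentyl-type secondary alcohols.

Step 15
Reactants: 23 primary tert-butyldiphenylsilyl ether
Product: 24 C1,C3-bis(methoxymethyl) ether
Conditions: MOMCl (6 equiv), i-Pr2NEt, Bu4NI (cat.), CH2Cl2, 40 °C
Reagents that add atoms: chloromethyl methyl ether, COCCl
Why: Williamson-type O-alkylation converts both secondary alcohols into methoxymethyl ethers, which withstand the hydride, organometallic and basic steps that follow.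

Step 16
Reactants: 24 C1,C3-bis(methoxymethyl) ether
Product: 25 C4-hydroxymethyl compound
Conditions: LiAlH4, THF, 0 °C → rt
Reagents that add atoms: none
Why: Hydride reduction of the hindered C4 methyl ester to the primary alcohol leaves silyl, benzyl and acetal ethers intact.

Step 17
Reactants: 25 C4-hydroxymethyl compound
Product: 26 C4-CH2OMs mesylate
Conditions: MsCl, Et3N, CH2Cl2, 0 °C
Reagents that add atoms: methanesulfonyl chloride, CS(=O)(=O)Cl
Why: Sulfonylation of the only free hydroxyl group.

Step 18
Reactants: 26 C4-CH2OMs mesylate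
Product: 27 C4-methyl compound
Conditions: LiEt3BH (5 equiv), THF, 0 → 65 °C
Reagents that add atoms: none
Why: SN2 hydride displacement of the neopentyl-type mesylate by lithium triethylborohydride, the standard reagent for hindered primary sulfonates, should turn C4–CH2OMs into the C4 methyl group.

Step 19
Reactants: 27 C4-methyl compound
Product: 28 C7-hydroxymethyl compound
Conditions: H2 (1 atm), 10% Pd/C, EtOAc, rt
Reagents that add atoms: none
Why: Hydrogenolysis of the benzyl ether frees the C7 side chain while silyl and methoxymethyl ethers remain.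

Step 20
Reactants: 28 C7-hydroxymethyl compound
Product: 29 C7 aldehyde
Conditions: Dess–Martin periodinane, NaHCO3, CH2Cl2, rt
Reagents that add atoms: none
Why: Dess–Martin oxidation of the primary alcohol gives the aldehyde, which sits on the upper face, also the thermodynamically preferred one.

Step 21
Reactants: 29 C7 aldehyde
Product: 31 diol (C7–CH(OH)CH3 as both epimers; C5–CH2OH), via silyl ether 30 (not isolated)
Conditions: MeMgBr, THF, −78 °C; then 1 M HCl, MeOH, rt
Reagents that add atoms: methylmagnesium bromide, C[Mg]Br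
Why: Grignard addition to the aldehyde gives the methyl carbinol, whose configuration is immaterial, and the acidic methanol work-up cleaves the primary tert-butyldimethylsilyl ether while the methoxymethyl and tert-butyldiphenylsilyl ethers survive.

Step 22
Reactants: 31 diol
Product: 32 keto aldehyde (C7 acetyl, C5 formyl)
Conditions: Dess–Martin periodinane (3 equiv), NaHCO3, CH2Cl2, rt
Reagents that add atoms: none
Why: Double Dess–Martin oxidation gives the C7 methyl ketone and the C5 aldehyde, both on the upper face of the cyclobutane.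

Step 23
Reactants: 32 keto aldehyde
Product: 34 tricyclic enone C8(=O)–C9=C10, via aldol 33 (not isolated)
Conditions: KOH, MeOH, 0 °C → rt
Reagents that add atoms: none
Why: Intramolecular aldol condensation, in which the methyl-ketone enolate (C9) adds to the cis-disposed aldehyde (C10) in a 6-(enolendo)-exo-trig closure and E1cB dehydration follows, should give the conjugated bicyclo[3.1.1]heptenone, the ring system of apoverbenone.

Step 24
Reactants: 34 tricyclic enone
Product: 35 C10-methyl ketone (CH3 directed toward C6)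
Conditions: Me2CuLi (from MeLi and CuI), Et2O, −78 → −30 °C; aq. NH4Cl
Reagents that add atoms: lithium dimethylcuprate, [Li+].C[Cu-]C
Why: Organocuprate conjugate addition should, as with verbenone-type enones, bring the methyl group to C10 from the side of the C6–H bridge, anti to the C4 bridge whose methyl overhangs the enone, which is the target configuration.

Step 25
Reactants: 35 C10-methyl ketone
Product: 36 C1,C3-diol
Conditions: Me2BBr, CH2Cl2, −78 °C; then aq. NaHCO3
Reagents that add atoms: none
Why: Lewis-acid cleavage of the methoxymethyl ethers by bromodimethylborane at low temperature should leave the ketone and the primary tert-butyldiphenylsilyl ether intact.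

Step 26
Reactants: 36 C1,C3-diol; 37 angelic acid
Product: 38 bis-angelate silyl ether
Conditions: 37 (6 equiv), 2,4,6-Cl3C6H2COCl, Et3N, toluene, rt; then 36, 80 °C
Reagents that add atoms: none
Why: Yamaguchi esterification through the mixed 2,4,6-trichlorobenzoic anhydride, run without DMAP so that the Z-angelate is not isomerised to the tiglate, should acylate both hindered secondary alcohols.

Step 27
Reactants: 38 bis-angelate silyl ether
Product: 39 CNP0287707.1
Conditions: HF·pyridine, pyridine, THF, 0 °C → rt
Reagents that add atoms: none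
Why: Fluoride-mediated desilylation under buffered acidic conditions should free the primary alcohol without acyl migration or angelate isomerisation.

**Compound list**

1 | (S)-benzyl glycidyl ether | O1[C@@H](C1)COCc1ccccc1 | starting material
2 | (S)-1-(benzyloxy)but-3-en-2-ol | O[C@@H](C=C)COCc1ccccc1 | intermediate
3 | allyloxy(tert-butyl)dimethylsilane | C=CCO[Si](C)(C)C(C)(C)C | starting material
4 | (S,E)-1-(benzyloxy)-5-(tert-butyldimethylsilyloxy)pent-3-en-2-ol | O[C@@H](/C=C/CO[Si](C)(C)C(C)(C)C)COCc1ccccc1 | intermediate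
5 | trimethyl orthoacetate | COC(C)(OC)OC | starting material
6 | ketene acetal (1-methoxyvinyl ether of 4) | C=C(OC)O[C@@H](/C=C/CO[Si](C)(C)C(C)(C)C)COCc1ccccc1 | intermediate
7 | methyl (R,E)-6-(benzyloxy)-3-[(tert-butyldimethylsilyloxy)methyl]hex-4-enoate | COC(=O)C[C@@H](CO[Si](C)(C)C(C)(C)C)/C=C/COCc1ccccc1 | intermediate
8 | trifluoroacetyl ester (2-trifluoroacetyl derivative of 7; C2 unassigned) | COC(=O)C(C(=O)C(F)(F)F)[C@@H](CO[Si](C)(C)C(C)(C)C)/C=C/COCc1ccccc1 | intermediate
9 | methyl (S,E)-6-(benzyloxy)-3-[(tert-butyldimethylsilyloxy)methyl]-2-diazohex-4-enoate | COC(=O)C(=[N+]=[N-])[C@@H](CO[Si](C)(C)C(C)(C)C)/C=C/COCc1ccccc1 | intermediate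
10 | methyl 2-exo-(benzyloxymethyl)-4-exo-[(tert-butyldimethylsilyloxy)methyl]bicyclo[1.1.0]butane-1-carboxylate (ester on C4; H on C6; CH2OTBS on C5; CH2OBn on C7) | COC(=O)[C@@]12[C@@H](CO[Si](C)(C)C(C)(C)C)[C@@H]1[C@H]2COCc1ccccc1 | intermediate
11 | ethyl vinyl ketone (pent-1-en-3-one) | CCC(=O)C=C | starting material
12 | (Z)-3-(triethylsilyloxy)penta-1,3-diene | C/C=C(\O[Si](CC)(CC)CC)C=C | intermediate
13 | triethylsilyl enol ether (C1=C2) of 14; C11 unassigned | CC[Si](CC)(CC)OC1=CC[C@]2(C(=O)OC)[C@@H](CO[Si](C)(C)C(C)(C)C)[C@@H]([C@H]2COCc2ccccc2)C1C | intermediate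
14 | methyl 7-(benzyloxymethyl)-8-[(tert-butyldimethylsilyloxy)methyl]-2-methyl-3-oxobicyclo[4.1.1]octane-6-carboxylate: C1 ketone; C4 ester and C5/C7 side chains upper; bridge lower; both C11 epimers | O=C1CC[C@]2(C(=O)OC)[C@@H](CO[Si](C)(C)C(C)(C)C)[C@@H]([C@H]2COCc2ccccc2)C1C | intermediate
15 | trimethylsilyl enol ether (C1=C2) of 14; C11 unassigned | C[Si](C)(C)OC1=CC[C@]2(C(=O)OC)[C@@H](CO[Si](C)(C)C(C)(C)C)[C@@H]([C@H]2COCc2ccccc2)C1C | intermediate
16 | C2–C3 enone of 14; C11 unassigned | O=C1C=C[C@]2(C(=O)OC)[C@@H](CO[Si](C)(C)C(C)(C)C)[C@@H]([C@H]2COCc2ccccc2)C1C | intermediate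
17 | 2-(trimethylsilyloxy)diene: C11(CH3)=C1(OSiMe3)–C2=C3 | CC1=C(O[Si](C)(C)C)C=C[C@]2(C(=O)OC)[C@@H](CO[Si](C)(C)C(C)(C)C)[C@H]1[C@H]2COCc1ccccc1 | intermediate
18 | C11-hydroxymethyl enone: C11 carries CH2OH to the C7 side and CH3 to the C5 side | O=C1C=C[C@]2(C(=O)OC)[C@@H](CO[Si](C)(C)C(C)(C)C)[C@@H]([C@H]2COCc2ccccc2)[C@@]1(C)CO | intermediate
19 | C2,C3-epoxy ketone of 18 (epoxide face unassigned) | O=C1C2OC2[C@]3(C(=O)OC)[C@@H](CO[Si](C)(C)C(C)(C)C)[C@@H]([C@H]3COCc3ccccc3)[C@@]1(C)CO | intermediate
20 | C1,C3-diketone | O=C1CC(=O)[C@]2(C(=O)OC)[C@@H](CO[Si](C)(C)C(C)(C)C)[C@@H]([C@H]2COCc2ccccc2)[C@@]1(C)CO | intermediate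
21 | hydroxy ketone: C1–OH to the C5 side; C3 ketone | O[C@@H]1CC(=O)[C@]2(C(=O)OC)[C@@H](CO[Si](C)(C)C(C)(C)C)[C@@H]([C@H]2COCc2ccccc2)[C@@]1(C)CO | intermediate
22 | triol: C1–OH to the C5 side; C3–OH to the C7 side; C11–CH2OH to the C7 side | O[C@@H]1C[C@@H](O)[C@]2(C(=O)OC)[C@@H](CO[Si](C)(C)C(C)(C)C)[C@@H]([C@H]2COCc2ccccc2)[C@@]1(C)CO | intermediate
23 | C11–CH2O tert-butyldiphenylsilyl ether of 22 | O[C@@H]1C[C@@H](O)[C@]2(C(=O)OC)[C@@H](CO[Si](C)(C)C(C)(C)C)[C@@H]([C@H]2COCc2ccccc2)[C@@]1(C)CO[Si](c1ccccc1)(c1ccccc1)C(C)(C)C | intermediate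
24 | C1,C3-bis(methoxymethyl) ether of 23 | COCO[C@@H]1C[C@@H](OCOC)[C@]2(C(=O)OC)[C@@H](CO[Si](C)(C)C(C)(C)C)[C@@H]([C@H]2COCc2ccccc2)[C@@]1(C)CO[Si](c1ccccc1)(c1ccccc1)C(C)(C)C | intermediate
25 | C4-hydroxymethyl compound (ester reduced) | COCO[C@@H]1C[C@@H](OCOC)[C@]2(CO)[C@@H](CO[Si](C)(C)C(C)(C)C)[C@@H]([C@H]2COCc2ccccc2)[C@@]1(C)CO[Si](c1ccccc1)(c1ccccc1)C(C)(C)C | intermediate
26 | C4–CH2OMs mesylate | COCO[C@@H]1C[C@@H](OCOC)[C@]2(COS(C)(=O)=O)[C@@H](CO[Si](C)(C)C(C)(C)C)[C@@H]([C@H]2COCc2ccccc2)[C@@]1(C)CO[Si](c1ccccc1)(c1ccccc1)C(C)(C)C | intermediate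
27 | C4-methyl compound | COCO[C@@H]1C[C@@H](OCOC)[C@]2(C)[C@@H](CO[Si](C)(C)C(C)(C)C)[C@@H]([C@H]2COCc2ccccc2)[C@@]1(C)CO[Si](c1ccccc1)(c1ccccc1)C(C)(C)C | intermediate
28 | C7-hydroxymethyl compound | COCO[C@@H]1C[C@@H](OCOC)[C@]2(C)[C@@H](CO[Si](C)(C)C(C)(C)C)[C@@H]([C@H]2CO)[C@@]1(C)CO[Si](c1ccccc1)(c1ccccc1)C(C)(C)C | intermediate
29 | C7 aldehyde | COCO[C@@H]1C[C@@H](OCOC)[C@]2(C)[C@@H](CO[Si](C)(C)C(C)(C)C)[C@@H]([C@H]2C=O)[C@@]1(C)CO[Si](c1ccccc1)(c1ccccc1)C(C)(C)C | intermediate
30 | silyl ether: C7–CH(OH)CH3 (both epimers) with C5–CH2OTBS | COCO[C@@H]1C[C@@H](OCOC)[C@]2(C)[C@@H](CO[Si](C)(C)C(C)(C)C)[C@@H]([C@H]2C(C)O)[C@@]1(C)CO[Si](c1ccccc1)(c1ccccc1)C(C)(C)C | intermediate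
31 | diol: C7–CH(OH)CH3 (both epimers) and C5–CH2OH | COCO[C@@H]1C[C@@H](OCOC)[C@]2(C)[C@@H](CO)[C@@H]([C@H]2C(C)O)[C@@]1(C)CO[Si](c1ccccc1)(c1ccccc1)C(C)(C)C | intermediate
32 | keto aldehyde: C7 acetyl and C5 formyl, both upper | COCO[C@@H]1C[C@@H](OCOC)[C@]2(C)[C@@H](C=O)[C@@H]([C@H]2C(C)=O)[C@@]1(C)CO[Si](c1ccccc1)(c1ccccc1)C(C)(C)C | intermediate
33 | aldol: C8 ketone with C10 carbinol (unassigned) | COCO[C@@H]1C[C@@H](OCOC)[C@]2(C)[C@@H]3[C@@H]([C@H]2C(=O)CC3O)[C@@]1(C)CO[Si](c1ccccc1)(c1ccccc1)C(C)(C)C | intermediate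
34 | tricyclic enone C8(=O)–C9=C10 | COCO[C@@H]1C[C@@H](OCOC)[C@]2(C)[C@@H]3[C@@H]([C@H]2C(=O)C=C3)[C@@]1(C)CO[Si](c1ccccc1)(c1ccccc1)C(C)(C)C | intermediate
35 | tricyclic ketone with C10–CH3 directed toward C6 | COCO[C@@H]1C[C@@H](OCOC)[C@]2(C)[C@@H]3[C@@H]([C@H]2C(=O)C[C@H]3C)[C@@]1(C)CO[Si](c1ccccc1)(c1ccccc1)C(C)(C)C | intermediate
36 | C1,C3-diol with C11–CH2O tert-butyldiphenylsilyl ether | O[C@@H]1C[C@@H](O)[C@]2(C)[C@@H]3[C@@H]([C@H]2C(=O)C[C@H]3C)[C@@]1(C)CO[Si](c1ccccc1)(c1ccccc1)C(C)(C)C | intermediate
37 | angelic acid, (Z)-2-methylbut-2-enoic acid | C/C=C(/C)C(=O)O | starting material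
38 | C1,C3-bis-angelate with C11–CH2O tert-butyldiphenylsilyl ether | C/C=C(/C)C(=O)O[C@@H]1C[C@@H](OC(=O)/C(C)=C\C)[C@]2(C)[C@@H]3[C@@H]([C@H]2C(=O)C[C@H]3C)[C@@]1(C)CO[Si](c1ccccc1)(c1ccccc1)C(C)(C)C | intermediate
39 | CNP0287707.1 | C/C=C(/C)C(=O)O[C@@H]1C[C@@H](OC(=O)/C(C)=C\C)[C@]2(C)[C@@H]3[C@@H]([C@H]2C(=O)C[C@H]3C)[C@@]1(C)CO | target

**Step count and risks**

Total: 27 steps. Longest linear sequence: 26 steps (steps 1–5 and 7–27, from 1 to 39); step 6 is the one-step side branch to the diene.

Steps most likely to fail: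

1. Step 7. With no cation-stabilising group on C6, the silyl-activated bicyclobutane may isomerise or oligomerise faster than the enol silane attacks, or the C4 enolate may close 1,2 instead of 1,4. The two bonds would then be made one after the other by known chemistry. Starting from 10, copper-catalysed homoconjugate addition of isopropenylmagnesium bromide (CuBr·SMe2, PBu3, THF) at C6, followed by alkylation of the resulting C4 ester enolate with 4-iodobut-1-ene on the same endo face, would give cyclobutane F1. Ring-closing metathesis (second-generation Hoveyda–Grubbs catalyst) would join the two alkenes to the trisubstituted C11=C1 alkene F2. Hydroboration–oxidation (BH3·THF, then NaBO3) would place the hydroxyl on the less substituted C1 to give alcohol F3, and Dess–Martin oxidation would return to ketone 14.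

2. Step 5. The β-branched carbene may undergo 1,2-hydride shift to a dienoate faster than it cyclopropanates, or it may add to the alkene face that turns the C5 side chain endo. The central bond would then be closed by anions in place of a carbene. From ester 7, Shi epoxidation with the enantiomeric (L-sorbose-derived) ketone catalyst would give the (3S,4S,5S)-epoxide F4. LiN(SiMe3)2 would trigger 3-exo-tet opening by the ester enolate to cyclopropyl carbinol F5, and mesylation would give mesylate F6. KN(SiMe3)2 would then close the second three-membered ring by internal SN2 displacement, the 1,3-elimination known for sulfonyl bicyclobutanes, to give 10. Both displacements invert, which fixes both side chains exo.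

3. Step 10. Aldol addition at the tetrasubstituted, neopentyl-like C11 terminus may be slow enough for protodesilylation back to 16 to win, or the catalyst may discriminate poorly between the two faces. C11 would then be quaternised by a palladium-catalysed decarboxylative asymmetric allylic alkylation and the allyl group trimmed. From enone 16, NaN(SiMe3)2 and allyl chloroformate would give dienyl carbonate F7. Pd2(dba)3 with (S)-t-BuPHOX would give the C11-allyl enone F8 (allyl to the C7 side by analogy with 2-methylcycloalkanones). RuHCl(CO)(PPh3)3 would move the double bond to give the propenyl enone F9. Ozonolysis selective for the electron-rich propenyl group (O3, pyridine, CH2Cl2, −78 °C; Me2S) would give aldehyde F10, and NaBH(OAc)3 would reduce the aldehyde alone to give 18.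

**Further compounds**

F1 | step 7 | cyclobutane: C4 carries CO2Me (upper) and but-3-enyl (lower); C6 carries isopropenyl (lower); C5–CH2OTBS and C7–CH2OBn upper | C=CCC[C@]1(C(=O)OC)[C@@H](CO[Si](C)(C)C(C)(C)C)[C@H](C(C)=C)[C@H]1COCc1ccccc1
F2 | step 7 | alkene: bicyclo[4.1.1]oct-2-ene with C11(CH3)=C1H; C4 ester; side chains as in 14 | CC1=CCC[C@]2(C(=O)OC)[C@@H](CO[Si](C)(C)C(C)(C)C)[C@H]1[C@H]2COCc1ccccc1
F3 | step 7 | alcohol: C1 carbinol corresponding to 14 (C1 and C11 unassigned) | OC1CC[C@]2(C(=O)OC)[C@@H](CO[Si](C)(C)C(C)(C)C)[C@@H]([C@H]2COCc2ccccc2)C1C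
F4 | step 5 | epoxide: methyl (3S,4S,5S)-6-(benzyloxy)-3-[(tert-butyldimethylsilyloxy)methyl]-4,5-epoxyhexanoate | COC(=O)C[C@@H](CO[Si](C)(C)C(C)(C)C)[C@@H]1O[C@H]1COCc1ccccc1
F5 | step 5 | cyclopropyl carbinol: methyl 2-[2-(benzyloxy)-1-hydroxyethyl]-3-[(tert-butyldimethylsilyloxy)methyl]cyclopropane-1-carboxylate; ring side chains trans; carbinol centre as in F4; C1 unassigned | COC(=O)C1[C@@H](CO[Si](C)(C)C(C)(C)C)[C@@H]1[C@@H](O)COCc1ccccc1
F6 | step 5 | mesylate of F5 | COC(=O)C1[C@@H](CO[Si](C)(C)C(C)(C)C)[C@@H]1[C@@H](OS(C)(=O)=O)COCc1ccccc1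
F7 | step 10 | dienyl carbonate: allyl carbonate of the C11=C1 dienol of 16 | CC1=C(OC(=O)OCC=C)C=C[C@]2(C(=O)OC)[C@@H](CO[Si](C)(C)C(C)(C)C)[C@H]1[C@H]2COCc1ccccc1
F8 | step 10 | C11-allyl enone: allyl to the C7 side, CH3 to the C5 side | O=C1C=C[C@]2(C(=O)OC)[C@@H](CO[Si](C)(C)C(C)(C)C)[C@@H]([C@H]2COCc2ccccc2)[C@@]1(C)CC=C
F9 | step 10 | propenyl enone: C11-(E)-prop-1-enyl | O=C1C=C[C@]2(C(=O)OC)[C@@H](CO[Si](C)(C)C(C)(C)C)[C@@H]([C@H]2COCc2ccccc2)[C@@]1(C)/C=C/C
F10 | step 10 | aldehyde: C11-formyl enone | O=C1C=C[C@]2(C(=O)OC)[C@@H](CO[Si](C)(C)C(C)(C)C)[C@@H]([C@H]2COCc2ccccc2)[C@@]1(C)C=O
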